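**Retrosynthetic overview**
- The quinone comes from para-oxygenation of 2-hexaprenyl-6-methoxyphenol. The only ring is the benzene ring bought in 2-bromo-6-methoxyphenol; no ring is built, it is only oxidised in the last step.
- Key bond C12–C13 of the side chain: lithiated farnesyl p-tolyl sulfone (farnesyl C1 used as a carbanion instead of its usual allyl-cation role) attacks a ring-bearing allylic bromide, so two "natural" allylic electrophile carbons are joined. Hydride then removes the sulfonyl group and the phenol ester in the same flask.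
- The allylic bromide comes from E-selective terminal SeO2 hydroxylation and Appel bromination of an aryl-farnesyl pivalate.
- The aryl-farnesyl pivalate comes from the ortho-lithiated phenoxide of 2-bromo-6-methoxyphenol and farnesyl bromide, pivaloylated in situ.
- Olefin geometry: C2, C6, C14 and C18 come from (2E,6E)-farnesyl bromide; C10 is set E in the SeO2 step.

Assumption: the target has no stereocentre, so "single enantiomer" is read as the single all-E (2E,6E,10E,14E,18E) isomer; (2E,6E)-farnesyl bromide is bought isomerically pure (≥95% E,E).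

**Step 1**
Reactants: 1 (2E,6E)-farnesyl bromide
Product: 2 (2E,6E)-farnesyl p-tolyl sulfone
Conditions: TolSO2Na (1.3 equiv), DMF, rt, 12 h
Reagents that add atoms: sodium p-toluenesulfinate, Cc1ccc(cc1)S(=O)[O-].[Na+]
Why: SN2 S-alkylation of the ambident sulfinate by the primary allylic bromide gives the allylic sulfone without allylic transposition, so both E olefins are carried over unchanged.

**Step 2**
Reactants: 3 2-bromo-6-methoxyphenol; 1 (2E,6E)-farnesyl bromide
Product: 6 2-methoxy-6-[(2E,6E)-farnesyl]phenyl pivalate, via dilithio phenoxide 4 (not isolated), via lithium aryloxide 5 (not isolated)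
Conditions: 3 (1.1 equiv), t-BuLi (3.3 equiv), THF, −78 °C, 1 h; CuBr·SMe2 (10 mol%), 1 (1.0 equiv), −78 → 0 °C; PivCl (1.5 equiv), 0 °C → rt
Reagents that add atoms: pivaloyl chloride, CC(C)(C)C(=O)Cl
Why: O-deprotonation and bromine–lithium exchange give an ortho-lithio phenoxide whose aryl carbanion (far more nucleophilic than the phenoxide oxygen) undergoes monovalent-copper-catalysed SN2 allylation at the primary allylic bromide with the E,E geometry retained, and the hindered phenoxide is then O-acylated in the same flask (an ester could not be present during the lithiation).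

**Step 3**
Reactants: 6 2-methoxy-6-[(2E,6E)-farnesyl]phenyl pivalate
Product: 7 2-[(2E,6E,10E)-12-hydroxy-3,7,11-trimethyldodeca-2,6,10-trien-1-yl]-6-methoxyphenyl pivalate
Conditions: SeO2 (0.3 equiv), t-BuOOH (70% aq., 3 equiv), salicylic acid (0.1 equiv), CH2Cl2, 0 °C → rt; stopped at ca. 60% conversion, 6 recovered
Reagents that add atoms: selenium dioxide, O=[Se]=O (catalytic oxygen carrier); tert-butyl hydroperoxide, CC(C)(C)OO (terminal oxygen source)
Why: catalytic SeO2 allylic oxidation (ene reaction then [2,3]-sigmatropic shift) prefers the terminal isopropylidene and oxidises the methyl trans to the chain, so the C10=C11 olefin becomes stereodefined as E; the acylated ring is too electron-poor to be oxidised.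

**Step 4**
Reactants: 7 2-[(2E,6E,10E)-12-hydroxy-3,7,11-trimethyldodeca-2,6,10-trien-1-yl]-6-methoxyphenyl pivalate
Product: 8 2-[(2E,6E,10E)-12-bromo-3,7,11-trimethyldodeca-2,6,10-trien-1-yl]-6-methoxyphenyl pivalate
Conditions: CBr4 (1.3 equiv), PPh3 (1.4 equiv), CH2Cl2, −20 → 0 °C, 30 min; short silica plug, used at once
Reagents that add atoms: carbon tetrabromide, BrC(Br)(Br)Br
Why: Appel bromination displaces the alkoxyphosphonium by bromide in an SN2 step at the primary allylic carbon under neutral conditions, without allylic transposition or E/Z leakage and without acid that could cyclise the polyene.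

**Step 5 (key step)**
Reactants: 8 2-[(2E,6E,10E)-12-bromo-3,7,11-trimethyldodeca-2,6,10-trien-1-yl]-6-methoxyphenyl pivalate; 2 (2E,6E)-farnesyl p-tolyl sulfone
Product: 11 2-[(2E,6E,10E,14E,18E)-hexaprenyl]-6-methoxyphenol, via lithiated sulfone 9 (not isolated), via sulfonyl pivalate 10 (not isolated)
Conditions: 2 (1.1 equiv), n-BuLi (1.05 equiv), THF, −78 °C, 30 min; 8 (1.0 equiv) in THF, −78 → −40 °C, 2 h; then PdCl2(dppp) [PdCl2(Ph2P(CH2)3PPh2)] (5 mol%), LiBHEt3 (6 equiv), 0 °C → rt, 3 h; sat. aq. NH4Cl
Reagents that add atoms: none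
Why: the α-sulfonyl allyl carbanion 9 makes farnesyl C1 (normally an allyl-cation carbon) a donor that displaces the primary allylic bromide of 8 in an α-selective SN2 alkylation (Biellmann-type allyl–allyl coupling) without touching the flanking E olefins; zerovalent palladium (formed from the divalent precatalyst) then ionises the allylic sulfone of 10 and LiBHEt3 delivers hydride to the less substituted allyl terminus (palladium-catalysed allylic hydride desulfonylation), keeping the C14=C15 olefin in place and E, while the same hydride cleaves the hindered pivalate without acid, which would close the ortho-prenyl phenol to a chroman.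

**Step 6**
Reactants: 11 2-[(2E,6E,10E,14E,18E)-hexaprenyl]-6-methoxyphenol
Product: 12 2-[(2E,6E,10E,14E,18E)-hexaprenyl]-6-methoxy-1,4-benzoquinone
Conditions: Co(salen) [Co(C16H14N2O2), divalent cobalt] (10 mol%), O2 (1 atm), DMF–CH2Cl2 (1:1), rt, 6 h
Reagents that add atoms: dioxygen, O=O
Why: salcomine-type aerobic phenol oxidation, in which the cobalt–superoxo species generates the phenoxyl radical and oxygenates its only free activated position (para, both ortho positions being blocked) to give the p-benzoquinone, leaving the isolated trisubstituted olefins untouched.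

**Compound list**
1 | (2E,6E)-1-bromo-3,7,11-trimethyldodeca-2,6,10-triene [(E,E)-farnesyl bromide] | BrC/C=C(\C)CC/C=C(\C)CCC=C(C)C | starting material
2 | 1-methyl-4-{[(2E,6E)-3,7,11-trimethyldodeca-2,6,10-trien-1-yl]sulfonyl}benzene [(E,E)-farnesyl p-tolyl sulfone] | Cc1ccc(cc1)S(=O)(=O)C/C=C(\C)CC/C=C(\C)CCC=C(C)C | intermediate
3 | 2-bromo-6-methoxyphenol | COc1cccc(Br)c1O | starting material
4 | lithium 2-lithio-6-methoxyphenoxide | COc1cccc([Li])c1O[Li] | intermediate (not isolated)
5 | lithium 2-methoxy-6-[(2E,6E)-3,7,11-trimethyldodeca-2,6,10-trien-1-yl]phenoxide | COc1cccc(C/C=C(\C)CC/C=C(\C)CCC=C(C)C)c1O[Li] | intermediate (not isolated)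
6 | 2-methoxy-6-[(2E,6E)-3,7,11-trimethyldodeca-2,6,10-trien-1-yl]phenyl 2,2-dimethylpropanoate | COc1cccc(C/C=C(\C)CC/C=C(\C)CCC=C(C)C)c1OC(=O)C(C)(C)C | intermediate
7 | 2-[(2E,6E,10E)-12-hydroxy-3,7,11-trimethyldodeca-2,6,10-trien-1-yl]-6-methoxyphenyl 2,2-dimethylpropanoate | COc1cccc(C/C=C(\C)CC/C=C(\C)CC/C=C(\C)CO)c1OC(=O)C(C)(C)C | intermediate
8 | 2-[(2E,6E,10E)-12-bromo-3,7,11-trimethyldodeca-2,6,10-trien-1-yl]-6-methoxyphenyl 2,2-dimethylpropanoate | COc1cccc(C/C=C(\C)CC/C=C(\C)CC/C=C(\C)CBr)c1OC(=O)C(C)(C)C | intermediate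
9 | [(2E,6E)-3,7,11-trimethyl-1-(p-tolylsulfonyl)dodeca-2,6,10-trien-1-yl]lithium | Cc1ccc(cc1)S(=O)(=O)C([Li])/C=C(\C)CC/C=C(\C)CCC=C(C)C | intermediate (not isolated)
10 | 2-methoxy-6-[(2E,6E,10E,14E,18E)-3,7,11,15,19,23-hexamethyl-13-(p-tolylsulfonyl)tetracosa-2,6,10,14,18,22-hexaen-1-yl]phenyl 2,2-dimethylpropanoate (racemic at C13) | COc1cccc(C/C=C(\C)CC/C=C(\C)CC/C=C(\C)CC(/C=C(\C)CC/C=C(\C)CCC=C(C)C)S(=O)(=O)c2ccc(C)cc2)c1OC(=O)C(C)(C)C | intermediate (not isolated)
11 | 2-methoxy-6-[(2E,6E,10E,14E,18E)-3,7,11,15,19,23-hexamethyltetracosa-2,6,10,14,18,22-hexaen-1-yl]phenol | COc1cccc(C/C=C(\C)CC/C=C(\C)CC/C=C(\C)CC/C=C(\C)CC/C=C(\C)CCC=C(C)C)c1O | intermediate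
12 | 2-methoxy-6-[(2E,6E,10E,14E,18E)-3,7,11,15,19,23-hexamethyltetracosa-2,6,10,14,18,22-hexaen-1-yl]cyclohexa-2,5-diene-1,4-dione (CHEBI:27752) | COC1=CC(=O)C=C(C/C=C(\C)CC/C=C(\C)CC/C=C(\C)CC/C=C(\C)CC/C=C(\C)CCC=C(C)C)C1=O | target

**Step count**
Total steps: 6. Longest linear sequence: 5 (steps 2 to 6; step 1 is a one-step branch).

**Three steps most likely to fail, with fallbacks**

Step 3 (terminal allylic oxidation). The internal allylic CH2 groups and the benzylic-allylic CH2 can compete, and the alcohol can over-oxidise to the enal. The fallback sets out from 6 and comes back at 7, and addresses the terminal olefin by hydroxybromination and rebuilding instead of an ene reaction. NBS in THF–H2O at 0 °C gives the terminal bromohydrin F1, and NaH in THF closes it to the terminal epoxide F2. HIO4·2H2O in THF–Et2O cleaves this, with loss of acetone, to the trisnor aldehyde F3. Wittig olefination with Ph3P=C(CH3)CHO in toluene at 80 °C gives the (E)-enal F4, its geometry fixed by the stabilised ylide. Luche reduction (NaBH4, CeCl3·7H2O, MeOH, 0 °C) then gives 7 without touching the aryl pivalate.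

Step 5 (key coupling with in-flask removal of sulfonyl and pivaloyl groups). The carbanion may attack the ester, and the palladium–hydride stage may stall or move the olefin. The fallback sets out from 8 (its partner is made from 1) and comes back at 11, and forms the C12–C13 bond without any sulfone by an allylbarium α,α′-coupling. LiCl in DMF converts 1 into (2E,6E)-farnesyl chloride F5. Activated zerovalent barium (from BaI2 and two equivalents of lithium biphenylide, Li(C12H10), THF, −78 °C) turns this into chloro(farnesyl)barium F6, an allylmetal that keeps its E geometry at −78 °C and reacts through its α-carbon. Addition of 8 at −78 °C gives the hexaprenylphenyl pivalate F7 directly; whether the hindered pivalate survives the allylbarium at −78 °C is the open point of this fallback. LiAlH4 (Et2O, 0 °C) removes the pivaloyl group to give 11.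

Step 2 (dianion allylation and in-situ acylation). Exchange on the electron-rich bromophenoxide may be incomplete, and SN2′ attack or homocoupling of the bromide can intrude. The fallback sets out from 1 and comes back at 6, and C-alkylates a phenoxide instead of using an aryl-metal. Sodium guaiacolate (commercial 2-methoxyphenol, NaH, toluene, rt) is treated with 1; in the non-polar medium the tight ion pair directs alkylation to the only free ortho carbon. This gives 2-farnesyl-6-methoxyphenol F8, separated from the O-farnesyl ether by chromatography. Pivaloylation (NaH, PivCl, THF, 0 °C) then gives 6.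

**Further compounds**
F1 | step 3 | 2-[(2E,6E)-10-bromo-11-hydroxy-3,7,11-trimethyldodeca-2,6-dien-1-yl]-6-methoxyphenyl 2,2-dimethylpropanoate (racemic) | COc1cccc(C/C=C(\C)CC/C=C(\C)CCC(Br)C(C)(C)O)c1OC(=O)C(C)(C)C
F2 | step 3 | 2-[(2E,6E)-9-(3,3-dimethyloxiran-2-yl)-3,7-dimethylnona-2,6-dien-1-yl]-6-methoxyphenyl 2,2-dimethylpropanoate (racemic) | COc1cccc(C/C=C(\C)CC/C=C(\C)CCC2OC2(C)C)c1OC(=O)C(C)(C)C
F3 | step 3 | 2-[(2E,6E)-3,7-dimethyl-10-oxodeca-2,6-dien-1-yl]-6-methoxyphenyl 2,2-dimethylpropanoate | COc1cccc(C/C=C(\C)CC/C=C(\C)CCC=O)c1OC(=O)C(C)(C)C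
F4 | step 3 | 2-methoxy-6-[(2E,6E,10E)-3,7,11-trimethyl-12-oxododeca-2,6,10-trien-1-yl]phenyl 2,2-dimethylpropanoate | COc1cccc(C/C=C(\C)CC/C=C(\C)CC/C=C(\C)C=O)c1OC(=O)C(C)(C)C
F5 | step 5 | (2E,6E)-1-chloro-3,7,11-trimethyldodeca-2,6,10-triene | ClC/C=C(\C)CC/C=C(\C)CCC=C(C)C
F6 | step 5 | chloro[(2E,6E)-3,7,11-trimethyldodeca-2,6,10-trien-1-yl]barium | Cl[Ba]C/C=C(\C)CC/C=C(\C)CCC=C(C)C
F7 | step 5 | 2-methoxy-6-[(2E,6E,10E,14E,18E)-3,7,11,15,19,23-hexamethyltetracosa-2,6,10,14,18,22-hexaen-1-yl]phenyl 2,2-dimethylpropanoate | COc1cccc(C/C=C(\C)CC/C=C(\C)CC/C=C(\C)CC/C=C(\C)CC/C=C(\C)CCC=C(C)C)c1OC(=O)C(C)(C)C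
F8 | step 2 | 2-methoxy-6-[(2E,6E)-3,7,11-trimethyldodeca-2,6,10-trien-1-yl]phenol | COc1cccc(C/C=C(\C)CC/C=C(\C)CCC=C(C)C)c1O
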